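**Plan**

- Ring numbering used here: in the cyclohexenedione, C1 bears the coumarin, C2 is the =CH, C3 is the ketone next to it, C4 is the C(OH)(prenyl) carbon, C5 is the CH2, and C6 is the second ketone. The retrosynthesis cuts C1=C2 and C3–C4 together. C2–C3 then leaves as glyoxal, and what remains is an open-chain 1-(coumarin-3-yl)-7-methyloct-6-ene-2,4-dione with a triphenylphosphorane on C1.
- Enabling feature: the =CH–C(=O) pair C2–C3 lies between C1, which sits between the coumarin and the C6 ketone and can therefore be a carbonyl-stabilised ylide carbon, and C4, an α-ketol carbon. The C3–C4 link joins two carbonyl-derived carbons of like polarity and is made by an acyl anion equivalent (the Breslow intermediate of a chiral triazolylidene) adding to the C4 ketone.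
- Forward order: the coumarin bicycle is made first (Perkin condensation). Its 3-methyl group is then turned into the ylide arm (bromide, phosphonium salt, acetyl ylide, chain extension with the prenylacetyl unit). The carbocycle is closed last, in the final step.
- Stereochemistry: the only stereocentre (C4, R) is created in the last step under control of the chiral carbene catalyst, and no later step can scramble it.

Key step: step 7

Assumption: the (5aR,10bS) enantiomer of the aminoindanol-derived triazolium salt is taken to deliver the R carbinol; both enantiomers are commercial, and the mirror-image salt is used if the sense of induction proves opposite.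

**Route**

Step 1
Reactants: 1 2-hydroxy-4-methoxybenzaldehyde
Product: 2 7-methoxy-3-methyl-2H-chromen-2-one
Conditions: (EtCO)2O (4 equiv), Et3N (2 equiv), neat, 140 °C
Reagents that add atoms: propionic anhydride, CCC(=O)OC(=O)CC
Why: Perkin coumarin synthesis, in which O-propionylation of the phenol and base-mediated condensation of the propionate α-carbon with the ortho formyl group close the lactone ring; no stereocentre is formed.

Step 2
Reactants: 2 7-methoxy-3-methyl-2H-chromen-2-one
Product: 3 3-(bromomethyl)-7-methoxy-2H-chromen-2-one
Conditions: NBS (1.05 equiv), AIBN (5 mol%), PhCF3, 85 °C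
Reagents that add atoms: N-bromosuccinimide, O=C1CCC(=O)N1Br
Why: Wohl–Ziegler radical bromination; the 3-methyl group is allylic to the lactone C3=C4 bond, and C3, the usual site of ionic bromination of coumarins, is blocked.

Step 3
Reactants: 3 3-(bromomethyl)-7-methoxy-2H-chromen-2-one
Product: 4 [(7-methoxy-2-oxo-2H-chromen-3-yl)methyl]triphenylphosphonium bromide
Conditions: PPh3 (1.05 equiv), toluene, 90 °C; the salt is filtered off
Reagents that add atoms: triphenylphosphine, c1ccc(cc1)P(c1ccccc1)c1ccccc1
Why: SN2 quaternisation of the phosphine by a reactive allylic bromide; the salt should precipitate.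

Step 4
Reactants: 4 [(7-methoxy-2-oxo-2H-chromen-3-yl)methyl]triphenylphosphonium bromide
Product: 7 7-methoxy-3-[2-oxo-1-(triphenyl-λ5-phosphanylidene)propyl]-2H-chromen-2-one, via phosphorus ylide 5 (not isolated), via acylphosphonium chloride 6 (not isolated)
Conditions: NaN(SiMe3)2 (1.0 equiv), THF, −78 °C; the ylide solution is added to AcCl (1.5 equiv), THF, −78 → 0 °C; then aqueous Na2CO3
Reagents that add atoms: acetyl chloride, CC(=O)Cl
Why: C-acylation of a semi-stabilised phosphorus ylide; inverse addition suppresses transylidation, and the acidic acylphosphonium salt is deprotonated by carbonate to the stabilised acyl ylide.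

Step 5
Reactants: 8 4-methylpent-3-enoic acid
Product: 10 N-methoxy-N,4-dimethylpent-3-enamide, via acyl imidazolide 9 (not isolated)
Conditions: 1,1'-carbonyldiimidazole (1.1 equiv), CH2Cl2, 0 → 23 °C; then MeNH(OMe)·HCl (1.2 equiv), 23 °C
Reagents that add atoms: N,O-dimethylhydroxylamine hydrochloride, CNOC.Cl
Why: amide formation through the acyl imidazolide (Weinreb amide synthesis); the near-neutral medium should keep the β,γ-alkene out of conjugation.

Step 6
Reactants: 7 7-methoxy-3-[2-oxo-1-(triphenyl-λ5-phosphanylidene)propyl]-2H-chromen-2-one; 10 N-methoxy-N,4-dimethylpent-3-enamide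
Product: 12 7-methoxy-3-[7-methyl-2,4-dioxo-1-(triphenyl-λ5-phosphanylidene)oct-6-en-1-yl]-2H-chromen-2-one, via lithium ylide enolate 11 (not isolated)
Conditions: LiN(i-Pr)2 (commercial solution, 1.1 equiv), THF, −78 °C; then 10 (1.2 equiv), −78 → −20 °C; saturated aqueous NH4Cl
Reagents that add atoms: none
Why: γ-deprotonation of the acetyl ylide gives an ylide anion that is acylated at its terminal carbon (Claisen-type acylation of a β-oxo ylide anion); the chelated tetrahedral adduct of the N-methoxy-N-methylamide should persist until quench, which prevents over-addition and deprotonation of the product.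

Step 7
Reactants: 12 7-methoxy-3-[7-methyl-2,4-dioxo-1-(triphenyl-λ5-phosphanylidene)oct-6-en-1-yl]-2H-chromen-2-one; 13 glyoxal
Product: 15 3-[(4R)-4-hydroxy-4-(3-methylbut-2-en-1-yl)-3,6-dioxocyclohex-1-en-1-yl]-7-methoxy-2H-chromen-2-one, via oxo-enal 14 (not isolated)
Conditions: 13 (1.1 equiv, anhydrous monomer in THF, cracked from the commercial trimer dihydrate over P4O10), slow addition of 12, THF–toluene, 0 → 40 °C; then (5aR,10bS)-2-(pentafluorophenyl)-5a,10b-dihydro-4H,6H-indeno[2,1-b][1,2,4]triazolo[4,3-d][1,4]oxazin-2-ium tetrafluoroborate (20 mol%), i-Pr2NEt (20 mol%), 23 °C; neutral work-up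
Reagents that add atoms: none
Why: Proposed new method: the ylide carbon of 12 olefinates one formyl group of glyoxal (Wittig reaction, loss of Ph3PO) to give the 4-oxo-enal 14, whose remaining formyl group is converted by the triazolylidene into a Breslow intermediate that adds as an acyl anion equivalent to the C4 ketone in a 6-exo-trig closure and then releases the carbene (intramolecular crossed benzoin), so that the ring C=C bond and the acyl–carbinol bond are made in one flask. The closest known reaction types are the Wittig olefination of aldehydes with 2,4-dioxoalkylidene phosphoranes, the enantioselective carbene-catalysed aldehyde–ketone benzoin cyclisation to six-membered α-ketols, and amine/carbene Michael–benzoin cascades that close onto one carbonyl of a 1,3-diketone. The single stereocentre, the carbinol carbon, is set under catalyst control: the aminoindanol backbone shields one face of the Breslow enaminol, and the ketone, held by the forming ring and by a hydrogen bond to the enaminol OH, should be attacked on the face that gives the R configuration. The step needs olefination at the ylide carbon and not at the methylene between the two carbonyls; this is secured because the phosphorane holds the neighbouring carbonyl as a phosphonium enolate and the Wittig stage is run without base. It also needs both alkene isomers of 14 to converge on the (2Z) isomer that alone can cyclise; this is expected because in the Breslow intermediate the electron pair is delocalised through the alkene into the C6 ketone, so the former C=C bond gains single-bond character and can rotate. Finally it needs acyl anion rather than homoenolate reactivity, which the N-pentafluorophenyl triazolium, the aprotic medium and the intramolecular ketone acceptor should favour.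

**Compound list**

1 | 2-hydroxy-4-methoxybenzaldehyde | COc1ccc(C=O)c(O)c1 | starting material
2 | 7-methoxy-3-methyl-2H-chromen-2-one | COc1ccc2cc(C)c(=O)oc2c1 | intermediate
3 | 3-(bromomethyl)-7-methoxy-2H-chromen-2-one | COc1ccc2cc(CBr)c(=O)oc2c1 | intermediate
4 | [(7-methoxy-2-oxo-2H-chromen-3-yl)methyl]triphenylphosphonium bromide | COc1ccc2cc(C[P+](c3ccccc3)(c3ccccc3)c3ccccc3)c(=O)oc2c1.[Br-] | intermediate
5 | 7-methoxy-3-[(triphenyl-λ5-phosphanylidene)methyl]-2H-chromen-2-one (phosphorus ylide, not isolated) | COc1ccc2cc(C=P(c3ccccc3)(c3ccccc3)c3ccccc3)c(=O)oc2c1 | intermediate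
6 | [1-(7-methoxy-2-oxo-2H-chromen-3-yl)-2-oxopropyl]triphenylphosphonium chloride (not isolated) | COc1ccc2cc(C(C(C)=O)[P+](c3ccccc3)(c3ccccc3)c3ccccc3)c(=O)oc2c1.[Cl-] | intermediate
7 | 7-methoxy-3-[2-oxo-1-(triphenyl-λ5-phosphanylidene)propyl]-2H-chromen-2-one | COc1ccc2cc(C(C(C)=O)=P(c3ccccc3)(c3ccccc3)c3ccccc3)c(=O)oc2c1 | intermediate
8 | 4-methylpent-3-enoic acid | CC(C)=CCC(=O)O | starting material
9 | 1-(4-methylpent-3-enoyl)-1H-imidazole (not isolated) | CC(C)=CCC(=O)n1ccnc1 | intermediate
10 | N-methoxy-N,4-dimethylpent-3-enamide | CON(C)C(=O)CC=C(C)C | intermediate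
11 | lithium 3-(7-methoxy-2-oxo-2H-chromen-3-yl)-3-(triphenyl-λ5-phosphanylidene)prop-1-en-2-olate (ylide anion, not isolated) | [Li+].COc1ccc2cc(C(C([O-])=C)=P(c3ccccc3)(c3ccccc3)c3ccccc3)c(=O)oc2c1 | intermediate
12 | 7-methoxy-3-[7-methyl-2,4-dioxo-1-(triphenyl-λ5-phosphanylidene)oct-6-en-1-yl]-2H-chromen-2-one | COc1ccc2cc(C(C(=O)CC(=O)CC=C(C)C)=P(c3ccccc3)(c3ccccc3)c3ccccc3)c(=O)oc2c1 | intermediate
13 | glyoxal (ethanedial) | O=CC=O | starting material
14 | 3-(7-methoxy-2-oxo-2H-chromen-3-yl)-9-methyl-4,6-dioxodeca-2,8-dienal (mixture of 2E and 2Z isomers, not isolated) | COc1ccc2cc(C(=CC=O)C(=O)CC(=O)CC=C(C)C)c(=O)oc2c1 | intermediate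
15 | 3-[(4R)-4-hydroxy-4-(3-methylbut-2-en-1-yl)-3,6-dioxocyclohex-1-en-1-yl]-7-methoxy-2H-chromen-2-one | COc1ccc2cc(C3=CC(=O)[C@@](O)(CC=C(C)C)CC3=O)c(=O)oc2c1 | target

**Step count and risks**

Total steps: 7. Longest linear sequence: 6 (steps 1, 2, 3, 4, 6, 7); step 5 is a one-step side branch.

Steps most likely to fail:

1. Step 7 (proposed new method). The Breslow intermediate of the enal may be protonated at its β-carbon (homoenolate or redox pathway) instead of adding to the ketone. The trans enal from the Wittig stage may fail to isomerise to the cyclisable form. Facial selectivity may be poor. The product, a quinone hydrate, may lose water under base. The fallback uses known chemistry, sets out from 12 and comes back at 15. The Wittig reaction of 12 with 13 is run alone and the enal 14 is isolated. Conjugate reduction of its ene-dicarbonyl unit with Hantzsch ester and catalytic dibenzylammonium trifluoroacetate (THF, 23 °C) gives the saturated keto aldehyde 3-(7-methoxy-2-oxo-2H-chromen-3-yl)-9-methyl-4,6-dioxodec-8-enal F1. The same chiral triazolium salt with i-Pr2NEt then closes F1 by the precedented benzoin cyclisation of an aliphatic aldehyde onto a ketone. This gives 3-[(4R)-4-hydroxy-4-(3-methylbut-2-en-1-yl)-2,5-dioxocyclohexyl]-7-methoxy-2H-chromen-2-one F2 as a mixture of epimers at the aryl-bearing carbon. Dehydrogenation with IBX (DMSO, 65 °C) can only take place between the aryl-bearing carbon and its CH2 neighbour, removes that epimeric centre and gives 15.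

2. Step 6. Proton transfer from the acidic allylic α-CH2 of amide 10 to the ylide anion, with migration of the alkene into conjugation, may outrun acyl substitution. The fallback sets out from 10 and 11 and comes back at 12. Amide 10 is reduced with i-Bu2AlH (THF, −78 °C) to 4-methylpent-3-enal F3, which is used at once. Aldol addition of the ylide anion 11 to F3 at −78 °C, which should be much faster than enolisation, gives 3-[4-hydroxy-7-methyl-2-oxo-1-(triphenyl-λ5-phosphanylidene)oct-6-en-1-yl]-7-methoxy-2H-chromen-2-one F4. Oxidation of the β-hydroxy ketone with Dess–Martin periodinane (CH2Cl2, NaHCO3, 0 °C), which stabilised ylides tolerate, gives 12.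

3. Step 2. Ionic bromination of the electron-rich benzo ring or double bromination of the methyl group may compete with the radical side-chain bromination. The fallback sets out from 1 and comes back at the ylide 5. A Morita–Baylis–Hillman reaction of 1 with tert-butyl acrylate (DABCO, CHCl3, 23 °C) gives tert-butyl 2-[hydroxy(2-hydroxy-4-methoxyphenyl)methyl]prop-2-enoate F5. Treatment with HCl in AcOH at reflux brings about lactonisation with allylic transposition and gives 3-(chloromethyl)-7-methoxy-2H-chromen-2-one F6. PPh3 in toluene at 90 °C gives [(7-methoxy-2-oxo-2H-chromen-3-yl)methyl]triphenylphosphonium chloride F7, which with NaN(SiMe3)2 gives the ylide 5 of step 4.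

**Further compounds**

F1 | step 7 | 3-(7-methoxy-2-oxo-2H-chromen-3-yl)-9-methyl-4,6-dioxodec-8-enal (racemic) | COc1ccc2cc(C(CC=O)C(=O)CC(=O)CC=C(C)C)c(=O)oc2c1
F2 | step 7 | 3-[(4R)-4-hydroxy-4-(3-methylbut-2-en-1-yl)-2,5-dioxocyclohexyl]-7-methoxy-2H-chromen-2-one (both epimers at the aryl-bearing carbon) | COc1ccc2cc(C3CC(=O)[C@@](O)(CC=C(C)C)CC3=O)c(=O)oc2c1
F3 | step 6 | 4-methylpent-3-enal | CC(C)=CCC=O
F4 | step 6 | 3-[4-hydroxy-7-methyl-2-oxo-1-(triphenyl-λ5-phosphanylidene)oct-6-en-1-yl]-7-methoxy-2H-chromen-2-one (racemic) | COc1ccc2cc(C(C(=O)CC(O)CC=C(C)C)=P(c3ccccc3)(c3ccccc3)c3ccccc3)c(=O)oc2c1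
F5 | step 2 | tert-butyl 2-[hydroxy(2-hydroxy-4-methoxyphenyl)methyl]prop-2-enoate (racemic) | COc1ccc(C(O)C(=C)C(=O)OC(C)(C)C)c(O)c1
F6 | step 2 | 3-(chloromethyl)-7-methoxy-2H-chromen-2-one | COc1ccc2cc(CCl)c(=O)oc2c1
F7 | step 2 | [(7-methoxy-2-oxo-2H-chromen-3-yl)methyl]triphenylphosphonium chloride | COc1ccc2cc(C[P+](c3ccccc3)(c3ccccc3)c3ccccc3)c(=O)oc2c1.[Cl-]
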